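The route rests on disconnecting the O1–C7a bond of the cis-fused γ-lactone (1-benzofuran-2-one numbering). The trans arrangement of the lactone oxygen at C7a and the free hydroxyl at C7 on the cyclohexane ring marks a former epoxide. An α-epoxide across C7–C7a is opened at C7a, 5-exo and with inversion, by the carbonyl oxygen of the propanoate arm on C3a. One acid-triggered operation thus closes the lactone, sets C7a, frees the C7 hydroxyl and gives the target. The precursor is a cyclohexene oxide bearing the ethyl propanoate arm, made by a Johnson–Claisen rearrangement that relays the C7 carbinol configuration to C3a and C3.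

Key step: step 12

Remark: locants follow the target (O1, C2, C3, C3a, C4, C5, C6, C7, C7a); β is the ring face that carries the C6 methyl group, α the face of the C6 vinyl group.

Step 1
Reactants: 1 4,4,5,5-tetramethyl-2-(prop-1-en-2-yl)-1,3,2-dioxaborolane; 2 4,4-dimethoxycyclohexa-2,5-dien-1-one
Product: 3 (5R)-4,4-dimethoxy-5-(prop-1-en-2-yl)cyclohex-2-en-1-one
Conditions: [RhCl(C2H4)2]2 (2.5 mol %), (R)-BINAP (6 mol %), KOH (0.3 equiv), 1,4-dioxane/H2O 10:1, 50 °C; neutral work-up
Reagents that add atoms: none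
Why: Hayashi–Miyaura rhodium-catalysed asymmetric 1,4-addition desymmetrises the achiral dienone; (R)-BINAP is chosen by analogy with the sense known for cyclohexenone so that C5 should form as (R), and the untouched second enone arm is kept for steps 5–9.

Step 2
Reactants: 3 (5R)-4,4-dimethoxy-5-(prop-1-en-2-yl)cyclohex-2-en-1-one
Product: 5 (5R,6S)-4,4-dimethoxy-6-methyl-5-(prop-1-en-2-yl)cyclohex-2-en-1-one, via lithium enolate 4 (not isolated)
Conditions: LiN(i-Pr)2 (1.05 equiv), THF, −78 °C; then MeI, −78 → −30 °C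
Reagents that add atoms: iodomethane, CI
Why: kinetic α'-deprotonation (the only enolisable site) and SN2 methylation of the cross-conjugated enolate, expected anti to the C5 group; this centre is re-enolised in step 3, so its configuration does not matter.

Step 3
Reactants: 5 (5R,6S)-4,4-dimethoxy-6-methyl-5-(prop-1-en-2-yl)cyclohex-2-en-1-one
Product: 7 (5S,6R)-6-(1-hydroxyethyl)-4,4-dimethoxy-6-methyl-5-(prop-1-en-2-yl)cyclohex-2-en-1-one (carbinol epimers), via lithium enolate 6 (not isolated)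
Conditions: LiN(i-Pr)2 (1.1 equiv), THF, −78 → −30 °C; then CH3CHO, −78 °C; AcOH quench at −78 °C
Reagents that add atoms: acetaldehyde, CC=O
Why: aldol addition of the tetrasubstituted enolate builds the quaternary C6; the aldehyde should approach anti to the C5 isopropenyl group (held pseudoaxial by A(1,2) strain with the enolate methyl), which puts the two-carbon unit α and the methyl β.

Step 4
Reactants: 7 (5S,6R)-6-(1-hydroxyethyl)-4,4-dimethoxy-6-methyl-5-(prop-1-en-2-yl)cyclohex-2-en-1-one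
Product: 8 (5S,6S)-6-ethenyl-4,4-dimethoxy-6-methyl-5-(prop-1-en-2-yl)cyclohex-2-en-1-one
Conditions: Burgess reagent (1.5 equiv), toluene, 70 °C
Reagents that add atoms: none
Why: Burgess dehydration (syn-elimination) can only take hydrogen from the carbinol methyl group because C6 is quaternary, so the terminal vinyl group should form under neutral conditions that spare the ketal.

Step 5
Reactants: 8 (5S,6S)-6-ethenyl-4,4-dimethoxy-6-methyl-5-(prop-1-en-2-yl)cyclohex-2-en-1-one
Product: 9 (2S,3S)-2-ethenyl-2-methyl-3-(prop-1-en-2-yl)cyclohex-5-ene-1,4-dione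
Conditions: TsOH·H2O (0.2 equiv), acetone/H2O 10:1, 23 °C
Reagents that add atoms: water, O
Why: acid-catalysed ketal hydrolysis unveils the C4 carbonyl; aromatisation by loss of methanol is no longer possible because C6 is quaternary.

Step 6
Reactants: 9 (2S,3S)-2-ethenyl-2-methyl-3-(prop-1-en-2-yl)cyclohex-5-ene-1,4-dione
Product: 10 (4R,5S,6S)-6-ethenyl-4-hydroxy-6-methyl-5-(prop-1-en-2-yl)cyclohex-2-en-1-one
Conditions: i-Bu2AlH (1.05 equiv), CH2Cl2, −78 °C; aq. KNaC4H4O6 work-up
Reagents that add atoms: none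
Why: 1,2-reduction by the bulky aluminium hydride should occur at the C4 carbonyl (next to a tertiary carbon) in preference to the C7 carbonyl (screened on both faces by the quaternary C6), and from the α face opposite the C6 methyl and C5 isopropenyl groups, giving the 4β-alcohol cis to C5.

Step 7
Reactants: 10 (4R,5S,6S)-6-ethenyl-4-hydroxy-6-methyl-5-(prop-1-en-2-yl)cyclohex-2-en-1-one
Product: 11 (1R,5S,6S)-5-ethenyl-5-methyl-4-oxo-6-(prop-1-en-2-yl)cyclohex-2-en-1-yl 2-methylpropanoate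
Conditions: (i-PrCO)2O (1.5 equiv), Et3N, DMAP (0.1 equiv), CH2Cl2, 0 °C
Reagents that add atoms: isobutyric anhydride, CC(C)C(=O)OC(=O)C(C)C
Why: DMAP-catalysed acylation of the only hydroxyl group installs the isobutyrate before any carboxyl group exists, so O4 can never lactonise onto the later side chain.

Step 8
Reactants: 11 (1R,5S,6S)-5-ethenyl-5-methyl-4-oxo-6-(prop-1-en-2-yl)cyclohex-2-en-1-yl 2-methylpropanoate
Product: 12 (1R,4S,5S,6S)-5-ethenyl-4-hydroxy-5-methyl-6-(prop-1-en-2-yl)cyclohex-2-en-1-yl 2-methylpropanoate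
Conditions: (R)-2-methyl-CBS-oxazaborolidine (0.3 equiv), catecholborane (1.5 equiv), toluene, −78 → −30 °C; MeOH quench, pH 7 work-up
Reagents that add atoms: none
Why: CBS reduction of the enone in the 1,2-sense; with the quaternary C6 as the large group the (R)-catalyst should deliver hydride to the α face and give the 7β-alcohol cis to the C4 ester, which catecholborane does not touch.

Step 9
Reactants: 12 (1R,4S,5S,6S)-5-ethenyl-4-hydroxy-5-methyl-6-(prop-1-en-2-yl)cyclohex-2-en-1-yl 2-methylpropanoate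
Product: 14 ethyl (2R)-2-[(1S,4R,5S,6R)-4-ethenyl-4-methyl-6-(2-methylpropanoyloxy)-5-(prop-1-en-2-yl)cyclohex-2-en-1-yl]propanoate, via ketene acetal 13 (not isolated)
Conditions: EtC(OEt)3 (8 equiv), EtCO2H (0.1 equiv), xylene, 140 °C, EtOH distilled off
Reagents that add atoms: triethyl orthopropionate, CCC(OCC)(OCC)OCC
Why: Johnson–Claisen rearrangement; the suprafacial [3,3] shift exchanges the 7β C–O bond for a 3aβ C–C bond, and because the β-axial C5 group blocks the chair, the boat transition state with the methyl group outside (anti to O7, reached because the ketene acetal isomers equilibrate) should give (3R).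

Step 10
Reactants: 14 ethyl (2R)-2-[(1S,4R,5S,6R)-4-ethenyl-4-methyl-6-(2-methylpropanoyloxy)-5-(prop-1-en-2-yl)cyclohex-2-en-1-yl]propanoate
Product: 16 ethyl (2R)-2-[(1S,4R,5R,6R)-4-ethenyl-4-methyl-6-(2-methylpropanoyloxy)-5-(3-oxoprop-1-en-2-yl)cyclohex-2-en-1-yl]propanoate, via allylic alcohol 15 (not isolated)
Conditions: SeO2 (0.5 equiv), t-BuOOH (3 equiv), CH2Cl2, 23 °C; then MnO2 (excess), CH2Cl2, 23 °C
Reagents that add atoms: selenium dioxide, O=[Se]=O; tert-butyl hydroperoxide, CC(C)(C)OO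
Why: Riley allylic oxidation (ene reaction, then [2,3]-shift) should attack the isopropenyl methyl group, since methyl is preferred over the C5 methine, the vinyl group has no allylic hydrogen and the hindered ring alkene offers only a methine; MnO2 then oxidises only the allylic alcohol.

Step 11
Reactants: 16 ethyl (2R)-2-[(1S,4R,5R,6R)-4-ethenyl-4-methyl-6-(2-methylpropanoyloxy)-5-(3-oxoprop-1-en-2-yl)cyclohex-2-en-1-yl]propanoate
Product: 17 ethyl (2R)-2-[(1S,2S,3R,4S,5S,6R)-2-ethenyl-2-methyl-4-(2-methylpropanoyloxy)-3-(3-oxoprop-1-en-2-yl)-7-oxabicyclo[4.1.0]heptan-5-yl]propanoate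
Conditions: mCPBA (1.1 equiv), NaHCO3, CH2Cl2, 0 °C
Reagents that add atoms: 3-chloroperbenzoic acid, O=C(OO)c1cccc(Cl)c1
Why: Prilezhaev epoxidation of the only electron-rich 1,2-disubstituted alkene (the enal alkene is electron-poor, the vinyl group monosubstituted and neopentyl), expected from the α face because the pseudoaxial C6 methyl and the axial C4 ester shield the β face.

Step 12
Reactants: 17 ethyl (2R)-2-[(1S,2S,3R,4S,5S,6R)-2-ethenyl-2-methyl-4-(2-methylpropanoyloxy)-3-(3-oxoprop-1-en-2-yl)-7-oxabicyclo[4.1.0]heptan-5-yl]propanoate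
Product: 20 (3R,3aS,4S,5R,6S,7S,7aS)-6-ethenyl-7-hydroxy-3,6-dimethyl-2-oxo-5-(3-oxoprop-1-en-2-yl)octahydro-1-benzofuran-4-yl 2-methylpropanoate, via dialkoxycarbenium ion 18 (not isolated), via hemiorthoester 19 (not isolated)
Conditions: TsOH·H2O (0.3 equiv), THF/H2O 10:1, 23 °C
Reagents that add atoms: water, O
Why: The protonated α-epoxide is opened at C7a by the carbonyl oxygen of the ethyl ester in an anti, SN2-like attack that gives dialkoxycarbenium ion 18; water adds to give hemiorthoester 19, which loses ethanol to leave the lactone. The closest known reaction type is the acid-catalysed conversion of γ,δ-epoxy esters into γ-lactones, the epoxide counterpart of halolactonisation. The only ring closed is the γ-lactone, by 5-exo-tet closure at C7a, and it is cis-fused because the ester arm on C3a and the new C7a–O1 bond are both β. C7a is set by inversion at the epoxide carbon and the C7 hydroxyl keeps the α configuration of the epoxide oxygen, so both follow from the epoxide face fixed in step 11. The step needs attack at C7a rather than C7, and participation by the propanoate rather than the C4 isobutyrate: C7 is neopentyl and would require 6-endo closure, opening at C7a is the trans-diaxial (Fürst–Plattner) mode, and the propanoate closes a five-membered ring whereas the isobutyrate would have to form a six-membered dioxanylium ion.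

Compound list
1 | 4,4,5,5-tetramethyl-2-(prop-1-en-2-yl)-1,3,2-dioxaborolane (isopropenylboronic acid pinacol ester) | CC(=C)B1OC(C)(C)C(C)(C)O1 | starting material
2 | 4,4-dimethoxycyclohexa-2,5-dien-1-one | COC1(OC)C=CC(=O)C=C1 | starting material
3 | (5R)-4,4-dimethoxy-5-(prop-1-en-2-yl)cyclohex-2-en-1-one | C1C(=O)C=CC(OC)(OC)[C@H]1C(C)=C | intermediate
4 | lithium (3R)-4,4-dimethoxy-3-(prop-1-en-2-yl)cyclohexa-1,5-dien-1-olate (lithium enolate of 3, not isolated) | [Li]OC1=C[C@H](C(C)=C)C(OC)(OC)C=C1 | intermediate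
5 | (5R,6S)-4,4-dimethoxy-6-methyl-5-(prop-1-en-2-yl)cyclohex-2-en-1-one | C[C@@H]1C(=O)C=CC(OC)(OC)[C@H]1C(C)=C | intermediate
6 | lithium (3S)-4,4-dimethoxy-2-methyl-3-(prop-1-en-2-yl)cyclohexa-1,5-dien-1-olate (lithium enolate of 5, not isolated) | [Li]OC1=C(C)[C@H](C(C)=C)C(OC)(OC)C=C1 | intermediate
7 | (5S,6R)-6-(1-hydroxyethyl)-4,4-dimethoxy-6-methyl-5-(prop-1-en-2-yl)cyclohex-2-en-1-one, mixture of carbinol epimers | CC(O)[C@]1(C)C(=O)C=CC(OC)(OC)[C@H]1C(C)=C | intermediate
8 | (5S,6S)-6-ethenyl-4,4-dimethoxy-6-methyl-5-(prop-1-en-2-yl)cyclohex-2-en-1-one | C=C[C@]1(C)C(=O)C=CC(OC)(OC)[C@H]1C(C)=C | intermediate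
9 | (2S,3S)-2-ethenyl-2-methyl-3-(prop-1-en-2-yl)cyclohex-5-ene-1,4-dione | C=C[C@]1(C)C(=O)C=CC(=O)[C@H]1C(C)=C | intermediate
10 | (4R,5S,6S)-6-ethenyl-4-hydroxy-6-methyl-5-(prop-1-en-2-yl)cyclohex-2-en-1-one | C=C[C@]1(C)C(=O)C=C[C@@H](O)[C@H]1C(C)=C | intermediate
11 | (1R,5S,6S)-5-ethenyl-5-methyl-4-oxo-6-(prop-1-en-2-yl)cyclohex-2-en-1-yl 2-methylpropanoate | C=C[C@]1(C)C(=O)C=C[C@@H](OC(=O)C(C)C)[C@H]1C(C)=C | intermediate
12 | (1R,4S,5S,6S)-5-ethenyl-4-hydroxy-5-methyl-6-(prop-1-en-2-yl)cyclohex-2-en-1-yl 2-methylpropanoate | C=C[C@]1(C)[C@@H](O)C=C[C@@H](OC(=O)C(C)C)[C@H]1C(C)=C | intermediate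
13 | (1R,4S,5S,6S)-4-{[(1E)-1-ethoxyprop-1-en-1-yl]oxy}-5-ethenyl-5-methyl-6-(prop-1-en-2-yl)cyclohex-2-en-1-yl 2-methylpropanoate (mixed ketene acetal, not isolated) | C=C[C@]1(C)[C@@H](O/C(OCC)=C/C)C=C[C@@H](OC(=O)C(C)C)[C@H]1C(C)=C | intermediate
14 | ethyl (2R)-2-[(1S,4R,5S,6R)-4-ethenyl-4-methyl-6-(2-methylpropanoyloxy)-5-(prop-1-en-2-yl)cyclohex-2-en-1-yl]propanoate | C=C[C@]1(C)C=C[C@@H]([C@@H](C)C(=O)OCC)[C@@H](OC(=O)C(C)C)[C@H]1C(C)=C | intermediate
15 | ethyl (2R)-2-[(1S,4R,5R,6R)-4-ethenyl-5-(3-hydroxyprop-1-en-2-yl)-4-methyl-6-(2-methylpropanoyloxy)cyclohex-2-en-1-yl]propanoate (not isolated) | C=C[C@]1(C)C=C[C@@H]([C@@H](C)C(=O)OCC)[C@@H](OC(=O)C(C)C)[C@H]1C(=C)CO | intermediate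
16 | ethyl (2R)-2-[(1S,4R,5R,6R)-4-ethenyl-4-methyl-6-(2-methylpropanoyloxy)-5-(3-oxoprop-1-en-2-yl)cyclohex-2-en-1-yl]propanoate | C=C[C@]1(C)C=C[C@@H]([C@@H](C)C(=O)OCC)[C@@H](OC(=O)C(C)C)[C@H]1C(=C)C=O | intermediate
17 | ethyl (2R)-2-[(1S,2S,3R,4S,5S,6R)-2-ethenyl-2-methyl-4-(2-methylpropanoyloxy)-3-(3-oxoprop-1-en-2-yl)-7-oxabicyclo[4.1.0]heptan-5-yl]propanoate (α-epoxide) | C=C[C@]1(C)[C@@H]2O[C@@H]2[C@@H]([C@@H](C)C(=O)OCC)[C@@H](OC(=O)C(C)C)[C@H]1C(=C)C=O | intermediate
18 | cyclic dialkoxycarbenium ion: the bicyclic skeleton of 20 with C2 as a cation bearing OEt and O1 (not isolated) | C=C[C@]1(C)[C@H](O)[C@H]2O[C+](OCC)[C@H](C)[C@H]2[C@@H](OC(=O)C(C)C)[C@H]1C(=C)C=O | intermediate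
19 | hemiorthoester: the bicyclic skeleton of 20 with C2 bearing OH and OEt, C2 epimers (not isolated) | C=C[C@]1(C)[C@H](O)[C@H]2OC(O)(OCC)[C@H](C)[C@H]2[C@@H](OC(=O)C(C)C)[C@H]1C(=C)C=O | intermediate
20 | (3R,3aS,4S,5R,6S,7S,7aS)-6-ethenyl-7-hydroxy-3,6-dimethyl-2-oxo-5-(3-oxoprop-1-en-2-yl)octahydro-1-benzofuran-4-yl 2-methylpropanoate | C=C[C@]1(C)[C@H](O)[C@H]2OC(=O)[C@H](C)[C@H]2[C@@H](OC(=O)C(C)C)[C@H]1C(=C)C=O | target

Total step count: 12. Longest linear sequence: 12 steps (1 and 2 to 20).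

Steps most likely to fail

Step 12. The weakly nucleophilic ester carbonyl may be outrun by participation of the C4 isobutyrate carbonyl, which would lead to acyl migration, or by cationic 1,2-shifts from C6 after premature epoxide ionisation. The fallback closes the same bond with a free carboxylic acid, which needs no acid catalyst; it sets out from 12 and comes back at 20. Acylation of 12 with propanoyl chloride (pyridine, DMAP, CH2Cl2) should give the mixed diester (1R,4S,5S,6S)-5-ethenyl-5-methyl-4-(propanoyloxy)-6-(prop-1-en-2-yl)cyclohex-2-en-1-yl 2-methylpropanoate F1. Soft enolisation of the propanoate only (n-Bu2BOTf, i-Pr2NEt, CH2Cl2, −78 → 23 °C; the α-branched isobutyrate should not enolise) followed by Ireland–Claisen rearrangement should give the acid (2R)-2-[(1S,4R,5S,6R)-4-ethenyl-4-methyl-6-(2-methylpropanoyloxy)-5-(prop-1-en-2-yl)cyclohex-2-en-1-yl]propanoic acid F2. Allylic oxidation (SeO2, t-BuOOH, CH2Cl2) should give the hydroxy acid F3, and Dess–Martin periodinane the enal acid F4. mCPBA (CH2Cl2, 0 → 23 °C) should then epoxidise the ring alkene from the α face, and the epoxy acid F5 should close spontaneously, 5-exo and anti, to 20.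

Step 9. Orthoester exchange at the hindered, neopentyl-type allylic alcohol may be sluggish at 140 °C, with ionisation or elimination competing, and the C3 configuration may erode if chair and boat transition states compete. The fallback generates the ketene acetal at low temperature by conjugate reduction; it sets out from 12 and comes back at 14. Acryloyl chloride (Et3N, CH2Cl2, 0 °C) should give the acrylate (1R,4S,5S,6S)-5-ethenyl-5-methyl-4-(prop-2-enoyloxy)-6-(prop-1-en-2-yl)cyclohex-2-en-1-yl 2-methylpropanoate F6. Catalytic [(Ph3P)CuH]6 with (EtO)2MeSiH (toluene, 0 → 60 °C) should effect a reductive Ireland–Claisen rearrangement to the silyl ester diethoxy(methyl)silyl (2R)-2-[(1S,4R,5S,6R)-4-ethenyl-4-methyl-6-(2-methylpropanoyloxy)-5-(prop-1-en-2-yl)cyclohex-2-en-1-yl]propanoate F7. Without isolation, CsF and EtI in DMF should convert F7 into 14.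

Step 10. The ene oxidation may show poor site selectivity between the isopropenyl methyl group, the C5 methine and the allylic methine of the ring alkene, and may over-oxidise. The fallback replaces the selenium ene reaction by chlorination and oxidation; it sets out from 14 and comes back at 16. Ene-type allylic chlorination with hypochlorous acid (Ca(OCl)2, solid CO2, CH2Cl2/H2O, 0 °C) should give the allylic chloride ethyl (2R)-2-[(1S,4R,5R,6R)-5-(3-chloroprop-1-en-2-yl)-4-ethenyl-4-methyl-6-(2-methylpropanoyloxy)cyclohex-2-en-1-yl]propanoate F8. Kornblum-type oxidation with N-methylmorpholine N-oxide (MeCN, 23 → 50 °C) should then give 16.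

Further compounds
F1 | step 12 | (1R,4S,5S,6S)-5-ethenyl-5-methyl-4-(propanoyloxy)-6-(prop-1-en-2-yl)cyclohex-2-en-1-yl 2-methylpropanoate | C=C[C@]1(C)[C@@H](OC(=O)CC)C=C[C@@H](OC(=O)C(C)C)[C@H]1C(C)=C
F2 | step 12 | (2R)-2-[(1S,4R,5S,6R)-4-ethenyl-4-methyl-6-(2-methylpropanoyloxy)-5-(prop-1-en-2-yl)cyclohex-2-en-1-yl]propanoic acid | C=C[C@]1(C)C=C[C@@H]([C@@H](C)C(=O)O)[C@@H](OC(=O)C(C)C)[C@H]1C(C)=C
F3 | step 12 | (2R)-2-[(1S,4R,5R,6R)-4-ethenyl-5-(3-hydroxyprop-1-en-2-yl)-4-methyl-6-(2-methylpropanoyloxy)cyclohex-2-en-1-yl]propanoic acid | C=C[C@]1(C)C=C[C@@H]([C@@H](C)C(=O)O)[C@@H](OC(=O)C(C)C)[C@H]1C(=C)CO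
F4 | step 12 | (2R)-2-[(1S,4R,5R,6R)-4-ethenyl-4-methyl-6-(2-methylpropanoyloxy)-5-(3-oxoprop-1-en-2-yl)cyclohex-2-en-1-yl]propanoic acid | C=C[C@]1(C)C=C[C@@H]([C@@H](C)C(=O)O)[C@@H](OC(=O)C(C)C)[C@H]1C(=C)C=O
F5 | step 12 | (2R)-2-[(1S,2S,3R,4S,5S,6R)-2-ethenyl-2-methyl-4-(2-methylpropanoyloxy)-3-(3-oxoprop-1-en-2-yl)-7-oxabicyclo[4.1.0]heptan-5-yl]propanoic acid | C=C[C@]1(C)[C@@H]2O[C@@H]2[C@@H]([C@@H](C)C(=O)O)[C@@H](OC(=O)C(C)C)[C@H]1C(=C)C=O
F6 | step 9 | (1R,4S,5S,6S)-5-ethenyl-5-methyl-4-(prop-2-enoyloxy)-6-(prop-1-en-2-yl)cyclohex-2-en-1-yl 2-methylpropanoate | C=C[C@]1(C)[C@@H](OC(=O)C=C)C=C[C@@H](OC(=O)C(C)C)[C@H]1C(C)=C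
F7 | step 9 | diethoxy(methyl)silyl (2R)-2-[(1S,4R,5S,6R)-4-ethenyl-4-methyl-6-(2-methylpropanoyloxy)-5-(prop-1-en-2-yl)cyclohex-2-en-1-yl]propanoate | C=C[C@]1(C)C=C[C@@H]([C@@H](C)C(=O)O[Si](C)(OCC)OCC)[C@@H](OC(=O)C(C)C)[C@H]1C(C)=C
F8 | step 10 | ethyl (2R)-2-[(1S,4R,5R,6R)-5-(3-chloroprop-1-en-2-yl)-4-ethenyl-4-methyl-6-(2-methylpropanoyloxy)cyclohex-2-en-1-yl]propanoate | C=C[C@]1(C)C=C[C@@H]([C@@H](C)C(=O)OCC)[C@@H](OC(=O)C(C)C)[C@H]1C(=C)CCl
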